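## Retrosynthetic overview

1. Lactone (3S,4S): the C3–CH2 bond comes from trans-selective enolate alkylation of (S)-lactone 23 with benzylic bromide 29 (rings C/D). 23 comes from copper hydride reduction of butenolide 22, made by Suzuki coupling of aryl bromide 19 with 4-(bromomethyl)furan-2(5H)-one 20.
2. Both 1,2-diaryl C3 units come from one open-chain triol 18: silylated as such for the ring A/B arm, or closed by acid to the trans-dihydrobenzofuran (rings C/D).
3. 18 comes from the key step, a tethered hypervalent-iodine 1,2-aryl shift on β-acyloxy ketone 15 (ring B moves from the carbonyl carbon to Cα, anti to the C–O bond).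
4. 15 comes from a catalytic asymmetric Mukaiyama aldol between acetophenone 5 and vanillin pivalate 10; all four benzene rings come from catechol.
5. Ring order: benzene rings (catechol) → dihydrobenzofuran ring (step 14) → lactone ring (enters as butenolide 20, saturated in step 13, alkylated in step 18).

Assumption: the target is taken as drawn, i.e. (1S,2S) open diol, (3S,4S) lactone, (2R,3S) dihydrobenzofuran; for the two ligand-controlled steps (7 and 13) the antipode named is the one expected to give the stated configuration, and its mirror image is used if the facial sense proves opposite.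

Ring letters: ring A = guaiacyl ring on the open carbinol; ring B = ring carrying the lactone C4 benzyl; ring C = benzofuran benzene ring; ring D = guaiacyl ring on benzofuran C2.

## Route

Step 1
Reactants: 1 catechol
Product: 2 guaiacol (2-methoxyphenol)
Conditions: MeI (1.0 equiv), K2CO3, acetone, reflux
Reagents that add atoms: iodomethane, CI
Why: Williamson mono-O-methylation with one equivalent of electrophile; unreacted catechol is recycled.

Step 2
Reactants: 2 guaiacol
Product: 3 4-bromo-2-methoxyphenol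
Conditions: NBS, MeCN, 0 °C
Reagents that add atoms: N-bromosuccinimide, O=C1CCC(=O)N1Br
Why: electrophilic aromatic bromination, directed para to the free hydroxyl.

Step 3
Reactants: 3 4-bromo-2-methoxyphenol
Product: 5 1-(5-bromo-2-hydroxy-3-methoxyphenyl)ethanone, via 4-bromo-2-methoxyphenyl acetate 4 (not isolated)
Conditions: Ac2O, DMAP (cat.), neat, rt; evaporate; TiCl4, PhCl, 110 °C; H2O work-up
Reagents that add atoms: acetic anhydride, CC(=O)OC(C)=O
Why: O-acetylation then Fries rearrangement; the para position is blocked, so the titanium-bound phenolate delivers the acetyl group to the ortho carbon.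

Step 4
Reactants: 2 guaiacol; 6 glyoxylic acid
Product: 9 vanillin (4-hydroxy-3-methoxybenzaldehyde), via 4-hydroxy-3-methoxymandelic acid 7 (not isolated), via 2-(4-hydroxy-3-methoxyphenyl)-2-oxoacetic acid 8 (not isolated)
Conditions: NaOH aq., 30 °C; then CuSO4 (cat.), air, 95 °C; H2SO4 to pH 3, heat
Reagents that add atoms: none
Why: para-selective hydroxyalkylation of the phenolate, copper-catalysed aerobic oxidation to the keto acid and decarboxylation (the industrial vanillin sequence).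

Step 5
Reactants: 9 vanillin
Product: 10 4-formyl-2-methoxyphenyl pivalate
Conditions: PivCl, Et3N, DMAP (cat.), CH2Cl2, 0 °C
Reagents that add atoms: pivaloyl chloride, CC(C)(C)C(=O)Cl
Why: O-acylation; the electron-poor ester keeps ring A from stabilising a benzylic cation in steps 8–9 and is cleaved without an extra step in step 10.

Step 6
Reactants: 5 1-(5-bromo-2-hydroxy-3-methoxyphenyl)ethanone
Product: 12 {1-[5-bromo-3-methoxy-2-(triisopropylsilyloxy)phenyl]vinyloxy}trimethylsilane, via aryl triisopropylsilyl ether ketone 11 (not isolated)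
Conditions: i-Pr3SiOTf (1.05 equiv), Et3N, CH2Cl2, 0 °C; then Me3SiOTf (1.2 equiv), 0 °C
Reagents that add atoms: triisopropylsilyl triflate, CC(C)[Si](C(C)C)(C(C)C)OS(=O)(=O)C(F)(F)F; trimethylsilyl triflate, C[Si](C)(C)OS(=O)(=O)C(F)(F)F
Why: the phenoxide is silylated first (fast), then soft enolisation of the methyl ketone gives the silyl enol ether.

Step 7
Reactants: 12 silyl enol ether; 10 4-formyl-2-methoxyphenyl pivalate
Product: 14 (S)-1-[5-bromo-3-methoxy-2-(triisopropylsilyloxy)phenyl]-3-hydroxy-3-[3-methoxy-4-(pivaloyloxy)phenyl]propan-1-one, via trichlorosilyl ether of the aldol 13 (not isolated)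
Conditions: SiCl4 (1.2 equiv), Denmark (S,S)-bisphosphoramide (binaphthyldiamine-derived, pentane-1,5-diyl-linked; 5 mol%), i-Pr2NEt (10 mol%), CH2Cl2, −78 °C; H2O work-up
Reagents that add atoms: none
Why: Mukaiyama aldol under Lewis-base-activated SiCl4 catalysis; the chiral trichlorosilyl cation binds the aldehyde and the enol ether attacks its Si face, setting the carbinol centre (S).

Step 8
Reactants: 14 β-hydroxy ketone
Product: 15 (1S)-3-[5-bromo-3-methoxy-2-(triisopropylsilyloxy)phenyl]-1-[3-methoxy-4-(pivaloyloxy)phenyl]-3-oxopropyl 2-iodobenzoate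
Conditions: 2-iodobenzoyl chloride, pyridine, DMAP (cat.), CH2Cl2, 0 °C
Reagents that add atoms: 2-iodobenzoyl chloride, O=C(Cl)c1ccccc1I
Why: esterification of the secondary alcohol under weak-base conditions (no β-elimination); it attaches the iodoarene that will act as internal oxidant.

Step 9
Reactants: 15 2-iodobenzoate
Product: 17 methyl (2R,3S)-2-[5-bromo-3-methoxy-2-(triisopropylsilyloxy)phenyl]-3-[(2-iodobenzoyl)oxy]-3-[3-methoxy-4-(pivaloyloxy)phenyl]propanoate, via tethered bis(acetoxy)-λ3-iodane 16 (not isolated)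
Conditions: Selectfluor (1.0 equiv), AcOH, MeCN, rt; evaporate, CH2Cl2, filter; then HC(OMe)3/MeOH, H2SO4 (1 equiv), 0.01 M, −20 °C to rt
Reagents that add atoms: trimethyl orthoformate, COC(OC)OC
Why: Proposed new method: a tethered hypervalent-iodine oxidative 1,2-aryl shift. The ester-bound trivalent iodine of 16 is delivered intramolecularly (seven-membered transition state) to the α-carbon of the enol ether formed in situ from the ketone and HC(OMe)3. In the allylic-strain-minimised conformer (carbinol C–H eclipsing the enol double bond) the tether reaches only the face that carries the C–O bond. Ring B then migrates from the ketal carbon to Cα anti to the departing aryl iodide (inversion), so it ends anti to the oxygen, i.e. (2R,3S), and the dimethoxycarbenium ion collapses to the methyl ester. The closest known reactions are the PhI(OAc)2/HC(OMe)3/H2SO4 rearrangement of alkyl aryl ketones to methyl 2-arylalkanoates and the ring contraction of flavanones under the same conditions; neither has been run with a substrate-bound iodane or with acyclic 1,2-stereocontrol.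

Step 10
Reactants: 17 methyl ester
Product: 18 (1S,2S)-2-[5-bromo-3-methoxy-2-(triisopropylsilyloxy)phenyl]-1-(4-hydroxy-3-methoxyphenyl)propane-1,3-diol
Conditions: i-Bu2AlH (8 equiv), CH2Cl2, −78 to 0 °C; aq. potassium sodium tartrate
Reagents that add atoms: none
Why: hydride reduction converts the methyl ester to the primary alcohol and cleaves the pivalate and the 2-iodobenzoate in the same operation; the reagent is non-basic, so the α-aryl centre is not epimerised.

Step 11
Reactants: 18 triol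
Product: 19 5-bromo-3-methoxy-1-[(1S,2S)-1-[3-methoxy-4-(triisopropylsilyloxy)phenyl]-1,3-bis(triisopropylsilyloxy)propan-2-yl]-2-(triisopropylsilyloxy)benzene
Conditions: i-Pr3SiOTf (4 equiv), 2,6-lutidine, CH2Cl2, 0 °C to rt
Reagents that add atoms: triisopropylsilyl triflate, CC(C)[Si](C(C)C)(C(C)C)OS(=O)(=O)C(F)(F)F
Why: exhaustive silylation of the phenol and both alcohols with the strong silyl triflate gives a uniformly base- and acid-tolerant protecting set.

Step 12
Reactants: 19 aryl bromide; 20 4-(bromomethyl)furan-2(5H)-one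
Product: 22 4-{3-[(1S,2S)-1-[3-methoxy-4-(triisopropylsilyloxy)phenyl]-1,3-bis(triisopropylsilyloxy)propan-2-yl]-5-methoxy-4-(triisopropylsilyloxy)benzyl}furan-2(5H)-one, via pinacol boronate 21 (not isolated)
Conditions: B2pin2, Pd(dppf)Cl2 (5 mol%), KOAc, dioxane, 90 °C; then 20, K3PO4, H2O (5 equiv), 50 °C
Reagents that add atoms: none
Why: one-pot Miyaura borylation and Suzuki–Miyaura coupling with the allylic bromide; reductive elimination at the CH2 terminus keeps the alkene conjugated with the lactone carbonyl.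

Step 13
Reactants: 22 butenolide
Product: 23 (S)-4-{3-[(1S,2S)-1-[3-methoxy-4-(triisopropylsilyloxy)phenyl]-1,3-bis(triisopropylsilyloxy)propan-2-yl]-5-methoxy-4-(triisopropylsilyloxy)benzyl}dihydrofuran-2(3H)-one
Conditions: Cu(OAc)2·H2O (3 mol%), (R)-DTBM-SEGPHOS (3 mol%), (EtO)2MeSiH (2 equiv), t-BuOH (2 equiv), toluene, 0 °C
Reagents that add atoms: none
Why: ligand-controlled copper hydride asymmetric conjugate reduction of a β-substituted butenolide; hydride goes to one face of the β-carbon and sets lactone C4 (S), and the copper enolate is protonated by t-BuOH.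

Step 14
Reactants: 18 triol
Product: 25 [(2R,3S)-5-bromo-2-(4-hydroxy-3-methoxyphenyl)-7-methoxy-2,3-dihydro-1-benzofuran-3-yl]methanol, via desilylated tetraol 24 (not isolated)
Conditions: TBAF (2.2 equiv), THF, 0 °C; then TsOH·H2O (3 equiv), CH2Cl2, rt
Reagents that add atoms: none
Why: fluoride frees the ring-B phenol; acid then ionises the para-hydroxybenzylic alcohol to a quinone methide, which the ortho-phenol traps (5-exo) anti to the CH2OH arm, giving the trans ring (2R,3S) whatever the carbinol configuration, with C3 fixed since step 9.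

Step 15
Reactants: 25 dihydrobenzofuran phenol alcohol
Product: 26 (2R,3S)-5-bromo-7-methoxy-2-[3-methoxy-4-(triisopropylsilyloxy)phenyl]-3-[(triisopropylsilyloxy)methyl]-2,3-dihydro-1-benzofuran
Conditions: i-Pr3SiCl (2.5 equiv), imidazole, DMF, rt
Reagents that add atoms: chlorotriisopropylsilane, CC(C)[Si](Cl)(C(C)C)C(C)C
Why: standard silylation of the phenol and the primary alcohol.

Step 16
Reactants: 26 aryl bromide
Product: 28 {(2R,3S)-7-methoxy-2-[3-methoxy-4-(triisopropylsilyloxy)phenyl]-3-[(triisopropylsilyloxy)methyl]-2,3-dihydro-1-benzofuran-5-yl}methanol, via aryllithium 27 (not isolated)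
Conditions: n-BuLi (1.1 equiv), THF, −78 °C; then (CH2O)n (excess), −78 °C to rt; H2O work-up
Reagents that add atoms: formaldehyde (as paraformaldehyde), C=O
Why: bromine–lithium exchange is faster than any deprotonation at −78 °C, and the aryllithium adds to formaldehyde to give the benzylic alcohol.

Step 17
Reactants: 28 benzylic alcohol
Product: 29 (2R,3S)-5-(bromomethyl)-7-methoxy-2-[3-methoxy-4-(triisopropylsilyloxy)phenyl]-3-[(triisopropylsilyloxy)methyl]-2,3-dihydro-1-benzofuran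
Conditions: CBr4, PPh3, CH2Cl2, 0 °C; used at once
Reagents that add atoms: carbon tetrabromide, BrC(Br)(Br)Br
Why: Appel reaction under neutral conditions, tolerated by the silyl ethers and the electron-rich benzylic position.

Step 18
Reactants: 23 (S)-lactone; 29 benzylic bromide
Product: 31 hexakis(triisopropylsilyl) ether of the target, (3S,4S)-lactone, via lithium enolate 30 (not isolated)
Conditions: LiN(SiMe3)2 (1.1 equiv), THF, −78 °C; then 29, DMPU, −78 to −40 °C
Reagents that add atoms: none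
Why: enolate alkylation of a β-benzyl-γ-butyrolactone; the electrophile approaches anti to the C4 substituent and gives the trans (3S,4S) lactone, as in established dibenzylbutyrolactone lignan syntheses.

Step 19
Reactants: 31 hexasilyl ether
Product: 32 target CNP0199264.1
Conditions: TBAF (8 equiv), AcOH (8 equiv), THF, 0 °C to rt
Reagents that add atoms: none
Why: buffered fluoride desilylation removes all six silyl groups without acid, which would close the second diol to a dihydrobenzofuran, and without strong base, which would open the lactone.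

## Compound list

1 | catechol | Oc1ccccc1O | starting material
2 | guaiacol | COc1ccccc1O | intermediate
3 | 4-bromo-2-methoxyphenol | COc1cc(Br)ccc1O | intermediate
4 | 4-bromo-2-methoxyphenyl acetate | COc1cc(Br)ccc1OC(C)=O | intermediate
5 | 1-(5-bromo-2-hydroxy-3-methoxyphenyl)ethanone | CC(=O)c1cc(Br)cc(OC)c1O | intermediate
6 | glyoxylic acid | O=CC(=O)O | starting material
7 | 4-hydroxy-3-methoxymandelic acid (racemic) | COc1cc(C(O)C(=O)O)ccc1O | intermediate
8 | 2-(4-hydroxy-3-methoxyphenyl)-2-oxoacetic acid | COc1cc(C(=O)C(=O)O)ccc1O | intermediate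
9 | vanillin | COc1cc(C=O)ccc1O | intermediate
10 | 4-formyl-2-methoxyphenyl pivalate | COc1cc(C=O)ccc1OC(=O)C(C)(C)C | intermediate
11 | 1-[5-bromo-3-methoxy-2-(triisopropylsilyloxy)phenyl]ethanone | CC(=O)c1cc(Br)cc(OC)c1O[Si](C(C)C)(C(C)C)C(C)C | intermediate
12 | {1-[5-bromo-3-methoxy-2-(triisopropylsilyloxy)phenyl]vinyloxy}trimethylsilane | C=C(O[Si](C)(C)C)c1cc(Br)cc(OC)c1O[Si](C(C)C)(C(C)C)C(C)C | intermediate
13 | (S)-trichlorosilyl ether of 14 | COc1cc([C@@H](O[Si](Cl)(Cl)Cl)CC(=O)c2cc(Br)cc(OC)c2O[Si](C(C)C)(C(C)C)C(C)C)ccc1OC(=O)C(C)(C)C | intermediate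
14 | (S)-1-[5-bromo-3-methoxy-2-(triisopropylsilyloxy)phenyl]-3-hydroxy-3-[3-methoxy-4-(pivaloyloxy)phenyl]propan-1-one | COc1cc([C@@H](O)CC(=O)c2cc(Br)cc(OC)c2O[Si](C(C)C)(C(C)C)C(C)C)ccc1OC(=O)C(C)(C)C | intermediate
15 | (1S)-3-[5-bromo-3-methoxy-2-(triisopropylsilyloxy)phenyl]-1-[3-methoxy-4-(pivaloyloxy)phenyl]-3-oxopropyl 2-iodobenzoate | COc1cc([C@@H](OC(=O)c2ccccc2I)CC(=O)c2cc(Br)cc(OC)c2O[Si](C(C)C)(C(C)C)C(C)C)ccc1OC(=O)C(C)(C)C | intermediate
16 | (1S)-3-[5-bromo-3-methoxy-2-(triisopropylsilyloxy)phenyl]-1-[3-methoxy-4-(pivaloyloxy)phenyl]-3-oxopropyl 2-[bis(acetyloxy)-λ3-iodanyl]benzoate | COc1cc([C@@H](OC(=O)c2ccccc2I(OC(C)=O)OC(C)=O)CC(=O)c2cc(Br)cc(OC)c2O[Si](C(C)C)(C(C)C)C(C)C)ccc1OC(=O)C(C)(C)C | intermediate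
17 | methyl (2R,3S)-2-[5-bromo-3-methoxy-2-(triisopropylsilyloxy)phenyl]-3-[(2-iodobenzoyl)oxy]-3-[3-methoxy-4-(pivaloyloxy)phenyl]propanoate | COc1cc([C@@H](OC(=O)c2ccccc2I)[C@H](C(=O)OC)c2cc(Br)cc(OC)c2O[Si](C(C)C)(C(C)C)C(C)C)ccc1OC(=O)C(C)(C)C | intermediate
18 | (1S,2S)-2-[5-bromo-3-methoxy-2-(triisopropylsilyloxy)phenyl]-1-(4-hydroxy-3-methoxyphenyl)propane-1,3-diol | COc1cc([C@@H](O)[C@H](CO)c2cc(Br)cc(OC)c2O[Si](C(C)C)(C(C)C)C(C)C)ccc1O | intermediate
19 | 5-bromo-3-methoxy-1-[(1S,2S)-1-[3-methoxy-4-(triisopropylsilyloxy)phenyl]-1,3-bis(triisopropylsilyloxy)propan-2-yl]-2-(triisopropylsilyloxy)benzene | COc1cc([C@@H](O[Si](C(C)C)(C(C)C)C(C)C)[C@H](CO[Si](C(C)C)(C(C)C)C(C)C)c2cc(Br)cc(OC)c2O[Si](C(C)C)(C(C)C)C(C)C)ccc1O[Si](C(C)C)(C(C)C)C(C)C | intermediate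
20 | 4-(bromomethyl)furan-2(5H)-one | O=C1C=C(CBr)CO1 | starting material
21 | pinacol boronate of 19 (Bpin in place of Br) | COc1cc([C@@H](O[Si](C(C)C)(C(C)C)C(C)C)[C@H](CO[Si](C(C)C)(C(C)C)C(C)C)c2cc(B3OC(C)(C)C(C)(C)O3)cc(OC)c2O[Si](C(C)C)(C(C)C)C(C)C)ccc1O[Si](C(C)C)(C(C)C)C(C)C | intermediate
22 | 4-{3-[(1S,2S)-1-[3-methoxy-4-(triisopropylsilyloxy)phenyl]-1,3-bis(triisopropylsilyloxy)propan-2-yl]-5-methoxy-4-(triisopropylsilyloxy)benzyl}furan-2(5H)-one | COc1cc([C@@H](O[Si](C(C)C)(C(C)C)C(C)C)[C@H](CO[Si](C(C)C)(C(C)C)C(C)C)c2cc(CC3=CC(=O)OC3)cc(OC)c2O[Si](C(C)C)(C(C)C)C(C)C)ccc1O[Si](C(C)C)(C(C)C)C(C)C | intermediate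
23 | (S)-4-{3-[(1S,2S)-1-[3-methoxy-4-(triisopropylsilyloxy)phenyl]-1,3-bis(triisopropylsilyloxy)propan-2-yl]-5-methoxy-4-(triisopropylsilyloxy)benzyl}dihydrofuran-2(3H)-one | COc1cc([C@@H](O[Si](C(C)C)(C(C)C)C(C)C)[C@H](CO[Si](C(C)C)(C(C)C)C(C)C)c2cc(C[C@@H]3COC(=O)C3)cc(OC)c2O[Si](C(C)C)(C(C)C)C(C)C)ccc1O[Si](C(C)C)(C(C)C)C(C)C | intermediate
24 | (1S,2S)-2-(5-bromo-2-hydroxy-3-methoxyphenyl)-1-(4-hydroxy-3-methoxyphenyl)propane-1,3-diol | COc1cc([C@@H](O)[C@H](CO)c2cc(Br)cc(OC)c2O)ccc1O | intermediate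
25 | [(2R,3S)-5-bromo-2-(4-hydroxy-3-methoxyphenyl)-7-methoxy-2,3-dihydro-1-benzofuran-3-yl]methanol | Brc1cc(OC)c2c(c1)[C@@H](CO)[C@H](c1ccc(O)c(OC)c1)O2 | intermediate
26 | (2R,3S)-5-bromo-7-methoxy-2-[3-methoxy-4-(triisopropylsilyloxy)phenyl]-3-[(triisopropylsilyloxy)methyl]-2,3-dihydro-1-benzofuran | Brc1cc(OC)c2c(c1)[C@@H](CO[Si](C(C)C)(C(C)C)C(C)C)[C@H](c1ccc(O[Si](C(C)C)(C(C)C)C(C)C)c(OC)c1)O2 | intermediate
27 | aryllithium from 26 (Li in place of Br) | [Li]c1cc(OC)c2c(c1)[C@@H](CO[Si](C(C)C)(C(C)C)C(C)C)[C@H](c1ccc(O[Si](C(C)C)(C(C)C)C(C)C)c(OC)c1)O2 | intermediate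
28 | {(2R,3S)-7-methoxy-2-[3-methoxy-4-(triisopropylsilyloxy)phenyl]-3-[(triisopropylsilyloxy)methyl]-2,3-dihydro-1-benzofuran-5-yl}methanol | OCc1cc(OC)c2c(c1)[C@@H](CO[Si](C(C)C)(C(C)C)C(C)C)[C@H](c1ccc(O[Si](C(C)C)(C(C)C)C(C)C)c(OC)c1)O2 | intermediate
29 | (2R,3S)-5-(bromomethyl)-7-methoxy-2-[3-methoxy-4-(triisopropylsilyloxy)phenyl]-3-[(triisopropylsilyloxy)methyl]-2,3-dihydro-1-benzofuran | BrCc1cc(OC)c2c(c1)[C@@H](CO[Si](C(C)C)(C(C)C)C(C)C)[C@H](c1ccc(O[Si](C(C)C)(C(C)C)C(C)C)c(OC)c1)O2 | intermediate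
30 | lithium enolate of 23 | COc1cc([C@@H](O[Si](C(C)C)(C(C)C)C(C)C)[C@H](CO[Si](C(C)C)(C(C)C)C(C)C)c2cc(C[C@@H]3COC([O-])=C3)cc(OC)c2O[Si](C(C)C)(C(C)C)C(C)C)ccc1O[Si](C(C)C)(C(C)C)C(C)C.[Li+] | intermediate
31 | hexakis(triisopropylsilyl) ether of the target, (3S,4S)-lactone, (1S,2S) open unit, (2R,3S) dihydrobenzofuran | COc1cc([C@@H](O[Si](C(C)C)(C(C)C)C(C)C)[C@H](CO[Si](C(C)C)(C(C)C)C(C)C)c2cc(C[C@@H]3COC(=O)[C@H]3Cc3cc(OC)c4c(c3)[C@@H](CO[Si](C(C)C)(C(C)C)C(C)C)[C@H](c3ccc(O[Si](C(C)C)(C(C)C)C(C)C)c(OC)c3)O4)cc(OC)c2O[Si](C(C)C)(C(C)C)C(C)C)ccc1O[Si](C(C)C)(C(C)C)C(C)C | intermediate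
32 | CNP0199264.1 | COc1cc([C@@H](O)[C@H](CO)c2cc(C[C@@H]3COC(=O)[C@H]3Cc3cc(OC)c4c(c3)[C@@H](CO)[C@H](c3ccc(O)c(OC)c3)O4)cc(OC)c2O)ccc1O | target

## Step count and risks

Total steps: 19. Longest linear sequence: 14 (steps 1, 2, 3, 6, 7, 8, 9, 10, 14, 15, 16, 17, 18, 19).

Step 9 (the proposed new step). It can fail through intermolecular iodination, ester participation at Cα, acid-promoted elimination to the chalcone, or an unexpected facial sense. The fallback uses known reactions only, sets out from 11 (isolated by stopping step 6 before the Me3SiOTf addition) and returns at 18. The classical PhI(OAc)2, HC(OMe)3, H2SO4 oxidative 1,2-aryl shift of this aryl methyl ketone gives methyl 2-[5-bromo-3-methoxy-2-(triisopropylsilyloxy)phenyl]acetate F1. LiN(i-Pr)2, t-BuMe2SiCl, THF/DMPU at −78 °C gives its tert-butyldimethylsilyl ketene acetal F2. The SiCl4/bisphosphoramide system of step 7, which is anti-selective for α-substituted silyl ketene acetals whatever their geometry, adds F2 to aldehyde 10 and gives methyl (2R,3S)-2-[5-bromo-3-methoxy-2-(triisopropylsilyloxy)phenyl]-3-hydroxy-3-[3-methoxy-4-(pivaloyloxy)phenyl]propanoate F3. i-Bu2AlH then reduces the ester and cleaves the pivalate to give 18.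

Step 12 (one-pot borylation and coupling with a base-sensitive allylic bromide). The fallback sets out from 19 and returns at 22, forming the benzyl–butenolide bond with reversed polarity. n-BuLi then paraformaldehyde gives {3-[(1S,2S)-1-[3-methoxy-4-(triisopropylsilyloxy)phenyl]-1,3-bis(triisopropylsilyloxy)propan-2-yl]-5-methoxy-4-(triisopropylsilyloxy)phenyl}methanol F4. CBr4/PPh3 gives the corresponding benzylic bromide F5. Zn dust and LiCl in THF give the benzylzinc bromide F6, which couples with commercial 4-bromofuran-2(5H)-one (seven non-hydrogen atoms) under Pd(PPh3)4 catalysis (Negishi) to give 22.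

Step 14 (acid cyclisation of a free para-hydroxybenzylic diol; possible loss of formaldehyde to a stilbene or cis/trans mixtures). The fallback sets out from 14 and returns at 25; it builds the dihydrobenzofuran by ring contraction and does not depend on step 9. TBAF/AcOH gives (S)-1-(5-bromo-2-hydroxy-3-methoxyphenyl)-3-hydroxy-3-[3-methoxy-4-(pivaloyloxy)phenyl]propan-1-one F7. Mitsunobu cyclisation (PPh3, DIAD, THF) with inversion gives (R)-6-bromo-8-methoxy-2-[3-methoxy-4-(pivaloyloxy)phenyl]chroman-4-one F8. The known PhI(OAc)2, HC(OMe)3, H2SO4 ring contraction of flavanones (1,2-shift of the fused aryl carbon) gives methyl (2R,3R)-5-bromo-7-methoxy-2-[3-methoxy-4-(pivaloyloxy)phenyl]-2,3-dihydro-1-benzofuran-3-carboxylate F9. i-Bu2AlH gives 25.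

## Further compounds

F1 | step 9 | methyl 2-[5-bromo-3-methoxy-2-(triisopropylsilyloxy)phenyl]acetate | COC(=O)Cc1cc(Br)cc(OC)c1O[Si](C(C)C)(C(C)C)C(C)C
F2 | step 9 | tert-butyl{2-[5-bromo-3-methoxy-2-(triisopropylsilyloxy)phenyl]-1-methoxyvinyloxy}dimethylsilane (E/Z mixture) | COC(O[Si](C)(C)C(C)(C)C)=Cc1cc(Br)cc(OC)c1O[Si](C(C)C)(C(C)C)C(C)C
F3 | step 9 | methyl (2R,3S)-2-[5-bromo-3-methoxy-2-(triisopropylsilyloxy)phenyl]-3-hydroxy-3-[3-methoxy-4-(pivaloyloxy)phenyl]propanoate | COc1cc([C@@H](O)[C@H](C(=O)OC)c2cc(Br)cc(OC)c2O[Si](C(C)C)(C(C)C)C(C)C)ccc1OC(=O)C(C)(C)C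
F4 | step 12 | {3-[(1S,2S)-1-[3-methoxy-4-(triisopropylsilyloxy)phenyl]-1,3-bis(triisopropylsilyloxy)propan-2-yl]-5-methoxy-4-(triisopropylsilyloxy)phenyl}methanol | COc1cc([C@@H](O[Si](C(C)C)(C(C)C)C(C)C)[C@H](CO[Si](C(C)C)(C(C)C)C(C)C)c2cc(CO)cc(OC)c2O[Si](C(C)C)(C(C)C)C(C)C)ccc1O[Si](C(C)C)(C(C)C)C(C)C
F5 | step 12 | 5-(bromomethyl)-3-methoxy-1-[(1S,2S)-1-[3-methoxy-4-(triisopropylsilyloxy)phenyl]-1,3-bis(triisopropylsilyloxy)propan-2-yl]-2-(triisopropylsilyloxy)benzene | COc1cc([C@@H](O[Si](C(C)C)(C(C)C)C(C)C)[C@H](CO[Si](C(C)C)(C(C)C)C(C)C)c2cc(CBr)cc(OC)c2O[Si](C(C)C)(C(C)C)C(C)C)ccc1O[Si](C(C)C)(C(C)C)C(C)C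
F6 | step 12 | benzylzinc bromide from F5 | COc1cc([C@@H](O[Si](C(C)C)(C(C)C)C(C)C)[C@H](CO[Si](C(C)C)(C(C)C)C(C)C)c2cc(C[Zn]Br)cc(OC)c2O[Si](C(C)C)(C(C)C)C(C)C)ccc1O[Si](C(C)C)(C(C)C)C(C)C
F7 | step 14 | (S)-1-(5-bromo-2-hydroxy-3-methoxyphenyl)-3-hydroxy-3-[3-methoxy-4-(pivaloyloxy)phenyl]propan-1-one | COc1cc([C@@H](O)CC(=O)c2cc(Br)cc(OC)c2O)ccc1OC(=O)C(C)(C)C
F8 | step 14 | (R)-6-bromo-8-methoxy-2-[3-methoxy-4-(pivaloyloxy)phenyl]chroman-4-one | O=C1C[C@H](c2ccc(OC(=O)C(C)(C)C)c(OC)c2)Oc2c(OC)cc(Br)cc12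
F9 | step 14 | methyl (2R,3R)-5-bromo-7-methoxy-2-[3-methoxy-4-(pivaloyloxy)phenyl]-2,3-dihydro-1-benzofuran-3-carboxylate | Brc1cc(OC)c2c(c1)[C@@H](C(=O)OC)[C@H](c1ccc(OC(=O)C(C)(C)C)c(OC)c1)O2
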